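**Plan**

1. The target is an achiral CH2-bridged pair of acetylphloroglucinol rings. Ring A is the 3-acetyl-2,6-dihydroxy-4-methoxyphenyl unit. Ring B is hexasubstituted: C1' acetyl, C2' OMe, C3' bridge CH2, C4' OH, C5' CH3, C6' OH.
2. Retrosynthetic cuts, in order: the ring A C–acetyl bond; then C4'–C5' and C6'–C1' of ring B; then the pyrone C3–CH2 bond; then the aryl–CHO bond.
3. The feature that allows the ring B cut: acetyl CH3, acetyl C=O, C1', C2'–OMe, C3' and C4' are the C6-methyl, C6, C5, C4–OMe, C3 and C2 of a 3-benzyl-4-methoxy-6-methyl-2-pyrone, and C5'(CH3)–C6' is a propanoate, so the C2' methoxyl is fixed by the pyrone and no phenol has to be differentiated.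
4. Forward: ring A and the pyrone ring are bought and joined through the bridge carbon (steps 1–4); ring B is made from the pyrone ring by opening and Claisen reclosure with the propanoate enolate (step 5); ring A is deprotected and acetylated last (steps 6–7).
5. Stereochemistry: none to set; the target has no stereocentre and no stereogenic double bond.

Key step: step 5

Remarks on the chemistry: compound 12 is drawn as the neutral keto form of the metal enolate that is actually present, and its C2 is a transient racemic centre. The alkene geometry of 6 and the enolate geometry of 10 and 11 have no bearing on the outcome.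

**Step 1**
Reactants: 1 5-methoxyresorcinol
Product: 2 1-methoxy-3,5-bis(methoxymethoxy)benzene
Conditions: NaH, MOMCl, DMF, 0 °C → rt
Reagents that add atoms: chloromethyl methyl ether, COCCl
Why: O-alkylation of both phenoxides with the hard electrophile MOMCl (Williamson-type acetal ether formation) is routine and installs the two ortho-directing groups needed for step 2.

**Step 2**
Reactants: 2 1-methoxy-3,5-bis(methoxymethoxy)benzene
Product: 4 4-methoxy-2,6-bis(methoxymethoxy)benzaldehyde, via aryllithium 3 (not isolated)
Conditions: n-BuLi, TMEDA, THF, 0 °C; DMF, −78 °C → rt; H2O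
Reagents that add atoms: N,N-dimethylformamide, CN(C)C=O
Why: Directed ortho-metalation should occur at the carbon flanked by the two OCH2OCH3 groups, the most acidic and doubly coordinated site, and the aryllithium is formylated by DMF.

**Step 3**
Reactants: 4 4-methoxy-2,6-bis(methoxymethoxy)benzaldehyde, 5 4-hydroxy-6-methyl-2H-pyran-2-one (triacetic acid lactone)
Product: 7 4-hydroxy-3-{[4-methoxy-2,6-bis(methoxymethoxy)phenyl]methyl}-6-methyl-2H-pyran-2-one, via Knoevenagel alkylidene 6 (not isolated)
Conditions: Hantzsch ester (diethyl 2,6-dimethyl-1,4-dihydropyridine-3,5-dicarboxylate), L-proline (cat.), EtOH, rt → 40 °C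
Reagents that add atoms: none
Why: Three-component reductive alkylation: proline-catalysed Knoevenagel condensation at the nucleophilic C3 of the pyrone gives alkylidene 6, which the Hantzsch ester should reduce by conjugate hydride transfer before a second pyrone can add; the MOM ethers tolerate the near-neutral medium.

**Step 4**
Reactants: 7 4-hydroxy-3-{[4-methoxy-2,6-bis(methoxymethoxy)phenyl]methyl}-6-methyl-2H-pyran-2-one
Product: 8 4-methoxy-3-{[4-methoxy-2,6-bis(methoxymethoxy)phenyl]methyl}-6-methyl-2H-pyran-2-one
Conditions: Me2SO4, K2CO3, acetone, reflux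
Reagents that add atoms: dimethyl sulfate, COS(=O)(=O)OC
Why: O-methylation of the vinylogous acid with Me2SO4/K2CO3 in acetone is the standard way to 4-methoxy-2-pyrones in preference to the 2-methoxy-4-pyrone isomers, and with ring A protected the pyrone OH is the only acidic site.

**Step 5**
Reactants: 8 4-methoxy-3-{[4-methoxy-2,6-bis(methoxymethoxy)phenyl]methyl}-6-methyl-2H-pyran-2-one, 9 methyl propanoate
Product: 13 1-(2,4-dihydroxy-6-methoxy-5-{[4-methoxy-2,6-bis(methoxymethoxy)phenyl]methyl}-3-methylphenyl)ethanone, via lithium enolate 10 (not isolated), via dichlorocerium enolate 11 (not isolated), via open-chain enolate 12 (not isolated)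
Conditions: 9 (excess), LiN(iPr)2, THF, −78 °C; anhydrous CeCl3, −78 °C; 8 added slowly, −78 → 0 °C; then Mg(OMe)2, MeOH, 60 °C; cold 1 M HCl to pH 5
Reagents that add atoms: none
Why: Proposed new method: the enolate 11 should add to the lactone carbonyl C2 of 8, and the tetrahedral adduct should collapse by expelling the C6–O enolate (a vinylogous β-diketonate leaving group) to give the open-chain enolate 12, a 3,5,7-triketo ester whose 5-carbonyl stays masked as the methyl enol ether, whose central double bond keeps the cis arrangement inherited from the ring, and which as an anion is protected from a second addition. After the switch to Mg(OMe)2 in MeOH, which also reprotonates any over-deprotonated β-keto ester, the enolate carbon that was pyrone C5 should attack the methyl ester in a 6-(enolexo)-exo-trig Claisen closure, and loss of methoxide followed by enolization gives the arene, so that C4'–C5' and C6'–C1' are formed and ring B is closed in one flask with the old C6 and its methyl as the acetyl group. The closest known reaction types are the Mg(OMe)2-mediated Claisen-mode cyclization of 3,5,7-triketo esters and of 6-acetonyl-4-hydroxy-2-pyrone to acetylphloroglucinols, and carbanion-induced ring transformations of 2-pyranones; the addition of an ester enolate to C2 of a 4-methoxy-2-pyrone as the opening event is the unprecedented part. No stereocentre is created, since C2 of 12 is a transient racemic centre that vanishes on aromatization. The step needs attack at C2 and not at C4, at C6 or at the acidic protons of the C6 methyl group: the C3 benzyl group screens C4, C6 is a fully substituted and oxygen-donated diene terminus, and the lithium enolate is converted into the weakly basic, oxophilic Cl2Ce enolate because such reagents favour carbonyl addition over proton transfer and conjugate addition. The competing aldol mode (ester α-carbon onto the methyl ketone) would give a quaternary carbon that cannot aromatize and should revert, while Mg chelation is known to steer such triketo esters to the Claisen mode.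

**Step 6**
Reactants: 13 1-(2,4-dihydroxy-6-methoxy-5-{[4-methoxy-2,6-bis(methoxymethoxy)phenyl]methyl}-3-methylphenyl)ethanone
Product: 14 1-{5-[(2,6-dihydroxy-4-methoxyphenyl)methyl]-2,4-dihydroxy-6-methoxy-3-methylphenyl}ethanone
Conditions: 3 M HCl, MeOH, 45 °C
Reagents that add atoms: none
Why: Acid-catalysed acetal cleavage of the two aryl MOM ethers, with methanol capturing the methoxymethyl cation as dimethoxymethane so that the electron-rich rings are not alkylated; the aryl methyl ethers and the ketone are inert.

**Step 7**
Reactants: 14 1-{5-[(2,6-dihydroxy-4-methoxyphenyl)methyl]-2,4-dihydroxy-6-methoxy-3-methylphenyl}ethanone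
Product: 16 1-{5-[(3-acetyl-2,6-dihydroxy-4-methoxyphenyl)methyl]-2,4-dihydroxy-6-methoxy-3-methylphenyl}ethanone (target), via ketiminium chloride 15 (not isolated)
Conditions: MeCN, ZnCl2, HCl (g), Et2O, 0 °C → rt; then H2O, 80 °C
Reagents that add atoms: acetonitrile, CC#N; water, O
Why: Hoesch acylation: ring A holds the only unsubstituted aromatic positions, two equivalent CH sites each ortho or para to three oxygen donors, so the nitrilium electrophile can enter only there, and the ketiminium salt 15 deactivates the ring against a second acylation before it is hydrolysed to the ketone.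

**Compound list**

1 | 5-methoxyresorcinol (5-methoxybenzene-1,3-diol) | COc1cc(O)cc(O)c1 | starting material
2 | 1-methoxy-3,5-bis(methoxymethoxy)benzene | COCOc1cc(OC)cc(OCOC)c1 | intermediate
3 | [4-methoxy-2,6-bis(methoxymethoxy)phenyl]lithium | [Li]c1c(OCOC)cc(OC)cc1OCOC | intermediate (not isolated)
4 | 4-methoxy-2,6-bis(methoxymethoxy)benzaldehyde | COCOc1cc(OC)cc(OCOC)c1C=O | intermediate
5 | 4-hydroxy-6-methyl-2H-pyran-2-one (triacetic acid lactone) | CC1=CC(O)=CC(=O)O1 | starting material
6 | 3-{[4-methoxy-2,6-bis(methoxymethoxy)phenyl]methylidene}-6-methyl-2H-pyran-2,4(3H)-dione (alkene geometry not defined) | COCOc1cc(OC)cc(OCOC)c1C=C1C(=O)C=C(C)OC1=O | intermediate (not isolated)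
7 | 4-hydroxy-3-{[4-methoxy-2,6-bis(methoxymethoxy)phenyl]methyl}-6-methyl-2H-pyran-2-one | COCOc1cc(OC)cc(OCOC)c1CC1=C(O)C=C(C)OC1=O | intermediate
8 | 4-methoxy-3-{[4-methoxy-2,6-bis(methoxymethoxy)phenyl]methyl}-6-methyl-2H-pyran-2-one | COCOc1cc(OC)cc(OCOC)c1CC1=C(OC)C=C(C)OC1=O | intermediate
9 | methyl propanoate | CCC(=O)OC | starting material
10 | lithium 1-methoxyprop-1-en-1-olate (methyl trans to O–Li) | C/C=C(/O[Li])OC | intermediate (not isolated)
11 | dichlorocerium 1-methoxyprop-1-en-1-olate, Cl2Ce–OC(OMe)=CHMe (methyl trans to O–Ce) | C/C=C(/O[Ce](Cl)Cl)OC | intermediate (not isolated)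
12 | methyl (4E)-5-methoxy-4-{[4-methoxy-2,6-bis(methoxymethoxy)phenyl]methyl}-2-methyl-3,7-dioxooct-4-enoate (racemic at C2; neutral keto form of the enolate) | COC(=O)C(C)C(=O)/C(Cc1c(OCOC)cc(OC)cc1OCOC)=C(/OC)CC(C)=O | intermediate (not isolated)
13 | 1-(2,4-dihydroxy-6-methoxy-5-{[4-methoxy-2,6-bis(methoxymethoxy)phenyl]methyl}-3-methylphenyl)ethanone | COCOc1cc(OC)cc(OCOC)c1Cc1c(O)c(C)c(O)c(C(C)=O)c1OC | intermediate
14 | 1-{5-[(2,6-dihydroxy-4-methoxyphenyl)methyl]-2,4-dihydroxy-6-methoxy-3-methylphenyl}ethanone | COc1cc(O)c(Cc2c(O)c(C)c(O)c(C(C)=O)c2OC)c(O)c1 | intermediate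
15 | 1-{3-[(3-acetyl-2,6-dihydroxy-4-methoxy-5-methylphenyl)methyl]-2,4-dihydroxy-6-methoxyphenyl}ethan-1-iminium chloride | COc1cc(O)c(Cc2c(O)c(C)c(O)c(C(C)=O)c2OC)c(O)c1C(C)=[NH2+].[Cl-] | intermediate (not isolated)
16 | 1-{5-[(3-acetyl-2,6-dihydroxy-4-methoxyphenyl)methyl]-2,4-dihydroxy-6-methoxy-3-methylphenyl}ethanone | COc1cc(O)c(Cc2c(O)c(C)c(O)c(C(C)=O)c2OC)c(O)c1C(C)=O | target

**Step count and risks**

Total steps: 7. Longest linear sequence: 7 steps (1 → 16); compounds 5 and 9 enter as bought materials.

Steps most likely to fail:

1. Step 5. The enolate may abstract a proton from the C6 methyl group or add in conjugate fashion at C6 instead of adding to the lactone carbonyl, or the opened chain may fail to close in the Claisen mode. The fallback builds the bridge by classical Mannich and ortho-quinone-methide chemistry on preformed acetophenones. It sets out from 1: Hoesch acetylation (MeCN, ZnCl2, HCl; then H2O) should give mainly 1-(2,4-dihydroxy-6-methoxyphenyl)ethanone F1. Nuclear C-methylation of part of F1 (MeI, NaOMe, MeOH) at the carbon between its two hydroxyls gives 1-(2,4-dihydroxy-6-methoxy-3-methylphenyl)ethanone F2. Aminomethylation of F2 at its single free ring position (CH2O, Me2NH, EtOH) gives 1-{5-[(dimethylamino)methyl]-2,4-dihydroxy-6-methoxy-3-methylphenyl}ethanone F3. Heating F3 with F1 in dioxane expels dimethylamine to an ortho-quinone methide, which F1 should capture at the carbon between its two hydroxyls. This rejoins the route at the target 16.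

2. Step 7. Under HCl/ZnCl2 the free phenols may be converted into imidates in place of ring C-acylation, or the electron-rich diarylmethane bridge may be cleaved by acid. The fallback installs the acetyl group by cross-coupling before deprotection and sets out from 13. Iodination with N-iodosuccinimide (CH2Cl2, 0 °C) at one of the two equivalent free positions of ring A gives 1-(2,4-dihydroxy-5-{[3-iodo-4-methoxy-2,6-bis(methoxymethoxy)phenyl]methyl}-6-methoxy-3-methylphenyl)ethanone F4. Stille coupling with tributyl(1-ethoxyvinyl)stannane (Pd(PPh3)4, CuI, dioxane, 90 °C) gives 1-(5-{[3-(1-ethoxyethenyl)-4-methoxy-2,6-bis(methoxymethoxy)phenyl]methyl}-2,4-dihydroxy-6-methoxy-3-methylphenyl)ethanone F5. Aqueous HCl in MeOH then hydrolyses the enol ether and removes both MOM groups in one operation. This rejoins the route at 16.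

3. Step 3. Condensation of the hindered, electron-rich aldehyde may be slow, and the alkylidene may be captured by a second pyrone faster than hydride is transferred. The fallback traps the alkylidene with a thiol and desulfurizes, and sets out from 4 and 5. Condensation in the presence of thiophenol (piperidine, AcOH, EtOH) gives racemic 4-hydroxy-3-{[4-methoxy-2,6-bis(methoxymethoxy)phenyl](phenylsulfanyl)methyl}-6-methyl-2H-pyran-2-one F6. Reductive desulfurization of F6 with Raney Ni in EtOH removes the phenylsulfanyl group. This rejoins the route at 7.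

**Further compounds**

F1 | step 5 | 1-(2,4-dihydroxy-6-methoxyphenyl)ethanone | CC(=O)c1c(O)cc(O)cc1OC
F2 | step 5 | 1-(2,4-dihydroxy-6-methoxy-3-methylphenyl)ethanone | CC(=O)c1c(O)c(C)c(O)cc1OC
F3 | step 5 | 1-{5-[(dimethylamino)methyl]-2,4-dihydroxy-6-methoxy-3-methylphenyl}ethanone | CC(=O)c1c(O)c(C)c(O)c(CN(C)C)c1OC
F4 | step 7 | 1-(2,4-dihydroxy-5-{[3-iodo-4-methoxy-2,6-bis(methoxymethoxy)phenyl]methyl}-6-methoxy-3-methylphenyl)ethanone | COCOc1cc(OC)c(I)c(OCOC)c1Cc1c(O)c(C)c(O)c(C(C)=O)c1OC
F5 | step 7 | 1-(5-{[3-(1-ethoxyethenyl)-4-methoxy-2,6-bis(methoxymethoxy)phenyl]methyl}-2,4-dihydroxy-6-methoxy-3-methylphenyl)ethanone | CCOC(=C)c1c(OC)cc(OCOC)c(Cc2c(O)c(C)c(O)c(C(C)=O)c2OC)c1OCOC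
F6 | step 3 | 4-hydroxy-3-{[4-methoxy-2,6-bis(methoxymethoxy)phenyl](phenylsulfanyl)methyl}-6-methyl-2H-pyran-2-one (racemic) | COCOc1cc(OC)cc(OCOC)c1C(Sc1ccccc1)C1=C(O)C=C(C)OC1=O
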